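**Plan**
- Retrosynthesis: the pyran O1–C2 bond is cut first, which leads back to an ortho-prenylphenol (prenyl on C4a, hydroxyl on C8a). Ring A is then cut at C4a–C5 and C6–C7.
- Feature used: in ring A (C4a, C5, C6, C7, C8, C8a; chromene numbering) the oxygen-bearing C7 and C8a are the ester and ketone carbons of a γ-prenylated acetoacetate, with C8 its α-carbon and C4a its γ-carbon. C5 (OMe) and C6 (arylacetyl) are the two sp carbons of a methoxy-substituted ynone.
- Forward: a γ-prenylated 1-methoxy-1,3-bis(silyloxy)diene (three steps from methyl acetoacetate) and a methoxy ynone (two steps from 4-methoxyphenylacetic acid) are joined. Ring A forms by [4+2] cycloaddition and aromatisation, then the pyran ring by DDQ cyclodehydrogenation.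
- Stereochemistry: the target has no stereocentre. Its cis C3=C4 bond is fixed by the ring, and the diene geometry is erased on aromatisation.

Key step: step 6

Remark: enol ether 5 and diene 7 are drawn as the 2E and (1Z,3Z) isomers, which are expected to predominate; any mixture of geometric isomers should serve equally, because none of these double bonds survives in the arene.

**Step 1**
Reactants: 1 methyl acetoacetate; 2 1-bromo-3-methylbut-2-ene
Product: 4 methyl 7-methyl-3-oxooct-6-enoate, via methyl acetoacetate dianion 3 (not isolated)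
Conditions: NaH, THF, 0 °C; n-BuLi, 0 °C; then 2, 0 → 25 °C; 1 M HCl quench
Reagents that add atoms: none
Why: Alkylation of the acetoacetate dianion, whose γ-carbanion is far more nucleophilic than the stabilised α-position, so SN2 displacement of the primary allylic bromide should give the γ-prenylated β-keto ester without α- or O-alkylation.

**Step 2**
Reactants: 4 methyl 7-methyl-3-oxooct-6-enoate
Product: 5 methyl (2E)-7-methyl-3-(trimethylsilyloxy)octa-2,6-dienoate
Conditions: Me3SiCl, Et3N, PhMe, 25 °C; filtered and concentrated under Ar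
Reagents that add atoms: chlorotrimethylsilane, C[Si](C)(C)Cl
Why: O-Silylation of the enolised β-keto ester with Me3SiCl and Et3N is the standard first stage in making 1,3-bis(silyloxy)dienes, and the isolated trisubstituted alkene is inert to it.

**Step 3**
Reactants: 5 methyl (2E)-7-methyl-3-(trimethylsilyloxy)octa-2,6-dienoate
Product: 7 (1Z,3Z)-1-methoxy-7-methyl-1,3-bis(trimethylsilyloxy)octa-1,3,6-triene, via lithium ester dienolate 6 (not isolated)
Conditions: LiN(i-Pr)2, THF, −78 °C; Me3SiCl, −78 → 25 °C; pentane, filtered under Ar, used crude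
Reagents that add atoms: chlorotrimethylsilane, C[Si](C)(C)Cl
Why: Kinetic γ-deprotonation of the β-silyloxy enoate gives the ester dienolate, which Me3SiCl traps on oxygen as the silyl ketene acetal, the standard preparation of 1-alkoxy-1,3-bis(silyloxy)dienes.

**Step 4**
Reactants: 8 4-methoxyphenylacetic acid
Product: 10 N-methoxy-2-(4-methoxyphenyl)-N-methylacetamide, via acyl imidazolide 9 (not isolated)
Conditions: 1,1'-carbonyldiimidazole, CH2Cl2, 25 °C; then MeNH(OMe)·HCl, 25 °C
Reagents that add atoms: N,O-dimethylhydroxylamine hydrochloride, CNOC.Cl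
Why: Carbonyldiimidazole activation to the acyl imidazolide followed by aminolysis is a standard Weinreb amide synthesis and avoids an acid chloride of the enolisable arylacetic acid.

**Step 5**
Reactants: 10 N-methoxy-2-(4-methoxyphenyl)-N-methylacetamide; 11 chloroacetaldehyde dimethyl acetal
Product: 13 4-methoxy-1-(4-methoxyphenyl)but-3-yn-2-one, via lithium methoxyacetylide 12 (not isolated)
Conditions: 11 (2 equiv), LiNEt2 (from n-BuLi and Et2NH, 3 equiv per 11), THF, 0 °C; then 10, −78 → −30 °C; inverse quench into cold aqueous NaH2PO4; used promptly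
Reagents that add atoms: none
Why: Lithium diethylamide converts the chloroacetal by successive loss of methanol and hydrogen chloride and a final deprotonation into lithium methoxyacetylide, which is acylated by the Weinreb amide without over-addition (Weinreb ketone synthesis) to give the alkynyl ketone.

**Step 6**
Reactants: 7 (1Z,3Z)-1-methoxy-7-methyl-1,3-bis(trimethylsilyloxy)octa-1,3,6-triene; 13 4-methoxy-1-(4-methoxyphenyl)but-3-yn-2-one
Product: 16 1-[2,4-dihydroxy-6-methoxy-5-(3-methylbut-2-en-1-yl)phenyl]-2-(4-methoxyphenyl)ethanone, via cyclohexadiene cycloadduct 14 (not isolated), via aryl bis(trimethylsilyl) ether 15 (not isolated)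
Conditions: 7 (2 equiv), PhMe, 25 → 80 °C, Ar, no Lewis acid; then 1 M HCl, THF, 0 °C
Reagents that add atoms: none
Why: Proposed new method: the electron-rich trioxygenated diene 7 should add across the push-pull alkyne of 13 in a strongly asynchronous Diels–Alder reaction, in which its most nucleophilic terminus C4 (future C4a, carrying the prenyl group) bonds to the ynone β-carbon (future C5, bearing OMe) and its ketene acetal carbon C1 (future C7) bonds to the α-carbon (future C6), with a Mukaiyama–Michael addition followed by Claisen closure as the polar limit of the same bond set. The closest known reaction type is the Diels–Alder reaction and aromatisation of 1-alkoxy-1,3-bis(silyloxy)dienes with acetylenic ketones and esters to give resorcinols, whereas a β-alkoxy ynone has not served as the 2π partner. Ring A closes as a six-membered carbocycle by [4+2] cycloaddition, which in the stepwise view is a 6-exo-trig attack of the allenolate α-carbon on the ester carbon. Cycloadduct 14 then loses methanol across the ketal carbon and the C4a–H to give arene 15, whose silyl ethers are hydrolysed in the acidic work-up, and since both sp3 centres of 14 are erased no stereocentre has to be controlled. The step needs head-to-tail regiochemistry and closure through C1 instead of C2: the first should follow from pairing the largest diene HOMO coefficient with the electrophilic β-carbon of the ynone, the second from running the reaction thermally without a Lewis acid, and the C5 methoxy should survive because only the ketal carbon carries a group that aromatisation can expel (methoxy, not silyloxy, as is usual for mixed methyl silyl ketene acetal dienes). A methoxyalkyne has no β-hydrogen for retro-ene loss to a ketene, so 13 should tolerate the heating.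

**Step 7**
Reactants: 16 1-[2,4-dihydroxy-6-methoxy-5-(3-methylbut-2-en-1-yl)phenyl]-2-(4-methoxyphenyl)ethanone
Product: 17 1-(7-hydroxy-5-methoxy-2,2-dimethyl-2H-chromen-6-yl)-2-(4-methoxyphenyl)ethanone
Conditions: DDQ (1.1 equiv), benzene, 80 °C
Reagents that add atoms: none
Why: DDQ cyclodehydrogenation of an ortho-prenylphenol, in which hydride abstraction from the benzylic and allylic CH2 gives an ortho-quinone methide that closes by oxa-6π electrocyclisation; only the C8a hydroxyl flanks the prenyl group (its other neighbour is the methoxy group) and the C7 hydroxyl is held in a hydrogen bond to the ketone.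

**Compound list**
1 | methyl acetoacetate | COC(=O)CC(C)=O | starting material
2 | 1-bromo-3-methylbut-2-ene | CC(C)=CCBr | starting material
3 | methyl acetoacetate α,γ-dianion (sodium lithium salt) | [Na+].[Li+].[CH2-]C(=O)[CH-]C(=O)OC | intermediate
4 | methyl 7-methyl-3-oxooct-6-enoate | COC(=O)CC(=O)CCC=C(C)C | intermediate
5 | methyl (2E)-7-methyl-3-(trimethylsilyloxy)octa-2,6-dienoate | COC(=O)/C=C(/O[Si](C)(C)C)CCC=C(C)C | intermediate
6 | lithium 1-methoxy-7-methyl-3-(trimethylsilyloxy)octa-1,3,6-trien-1-olate | [Li+].COC([O-])=CC(O[Si](C)(C)C)=CCC=C(C)C | intermediate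
7 | (1Z,3Z)-1-methoxy-7-methyl-1,3-bis(trimethylsilyloxy)octa-1,3,6-triene | CO/C(O[Si](C)(C)C)=C/C(/O[Si](C)(C)C)=C/CC=C(C)C | intermediate
8 | 4-methoxyphenylacetic acid | COc1ccc(CC(=O)O)cc1 | starting material
9 | 1-(1H-imidazol-1-yl)-2-(4-methoxyphenyl)ethanone | COc1ccc(CC(=O)n2ccnc2)cc1 | intermediate
10 | N-methoxy-2-(4-methoxyphenyl)-N-methylacetamide | COc1ccc(CC(=O)N(C)OC)cc1 | intermediate
11 | chloroacetaldehyde dimethyl acetal (2-chloro-1,1-dimethoxyethane) | COC(CCl)OC | starting material
12 | lithium methoxyacetylide | [Li]C#COC | intermediate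
13 | 4-methoxy-1-(4-methoxyphenyl)but-3-yn-2-one | COC#CC(=O)Cc1ccc(OC)cc1 | intermediate
14 | 1-[2,6-dimethoxy-3-(3-methylbut-2-en-1-yl)-4,6-bis(trimethylsilyloxy)cyclohexa-1,4-dien-1-yl]-2-(4-methoxyphenyl)ethanone (racemic diastereomer mixture) | COC1=C(C(=O)Cc2ccc(OC)cc2)C(OC)(O[Si](C)(C)C)C=C(O[Si](C)(C)C)C1CC=C(C)C | intermediate
15 | 1-[2-methoxy-3-(3-methylbut-2-en-1-yl)-4,6-bis(trimethylsilyloxy)phenyl]-2-(4-methoxyphenyl)ethanone | COc1ccc(CC(=O)c2c(O[Si](C)(C)C)cc(O[Si](C)(C)C)c(CC=C(C)C)c2OC)cc1 | intermediate
16 | 1-[2,4-dihydroxy-6-methoxy-5-(3-methylbut-2-en-1-yl)phenyl]-2-(4-methoxyphenyl)ethanone | COc1ccc(CC(=O)c2c(O)cc(O)c(CC=C(C)C)c2OC)cc1 | intermediate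
17 | 1-(7-hydroxy-5-methoxy-2,2-dimethyl-2H-chromen-6-yl)-2-(4-methoxyphenyl)ethanone | COc1ccc(CC(=O)c2c(O)cc3c(c2OC)C=CC(C)(C)O3)cc1 | target

**Count**
Total steps: 7. Longest linear sequence: 5 steps (1 → 4 → 5 → 7 → 16 → 17).

**Steps most likely to fail**

Step 6. The donor-substituted alkyne may react so slowly that protodesilylation or thermal decay of the diene wins. Ring closure may also run through the central C2 of the diene onto the ketone carbonyl instead of through the ketene acetal carbon. The fallback uses known chemistry only, sets out from acid 8 and returns at 16.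
- Friedel–Crafts acylation of 5-methoxyresorcinol with 8 (BF3·OEt2, 85 °C) should give, as the main regioisomer from attack para to a hydroxyl, 1-(2,4-dihydroxy-6-methoxyphenyl)-2-(4-methoxyphenyl)ethanone F1.
- The non-chelated para hydroxyl is protected (MeOCH2Cl, i-Pr2NEt, CH2Cl2, 0 °C) to give 1-[2-hydroxy-6-methoxy-4-(methoxymethoxy)phenyl]-2-(4-methoxyphenyl)ethanone F2.
- Mitsunobu etherification of the remaining chelated hydroxyl with 3-methylbut-2-en-1-ol (PPh3, diisopropyl azodicarboxylate, THF) gives 1-[2-methoxy-4-(methoxymethoxy)-6-(3-methylbut-2-en-1-yloxy)phenyl]-2-(4-methoxyphenyl)ethanone F3.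
- Heating in N,N-diethylaniline at about 200 °C should move the prenyl group by a Claisen then Cope sequence to the position para to the ether oxygen. That is the carbon between the methoxy and methoxymethoxy groups, so the product is 1-[6-hydroxy-2-methoxy-4-(methoxymethoxy)-3-(3-methylbut-2-en-1-yl)phenyl]-2-(4-methoxyphenyl)ethanone F4.
- Mild acid methanolysis (HCl, MeOH, 25 °C) removes the acetal and gives 16.

Step 5. The acetylide or residual amide base may enolise the amide at its benzylic position instead of adding. Diethylamine may also add to the ynone, or the ynol ether may hydrate during work-up. The fallback sets out from 10 (with acetylide 12 made from 11 as before) and returns at 13.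
- Reduction of 10 with i-Bu2AlH (THF, −78 °C) gives (4-methoxyphenyl)acetaldehyde F5.
- 12 adds to F5 at −78 °C, faster than enolisation, to give racemic 4-methoxy-1-(4-methoxyphenyl)but-3-yn-2-ol F6.
- Oxidation with activated MnO2 (CH2Cl2, 25 °C) or Dess–Martin periodinane buffered with NaHCO3 gives 13.

Step 7. DDQ may over-oxidise the material, either at the anisyl-activated methylene of the deoxybenzoin or at the electron-rich chromene once formed. The fallback sets out from 16 and returns at 17.
- PhSeCl (CH2Cl2, −78 °C) should trigger 6-endo selenoetherification through the C8a hydroxyl at the tertiary carbon, giving racemic 1-[7-hydroxy-5-methoxy-2,2-dimethyl-3-(phenylselanyl)-3,4-dihydro-2H-chromen-6-yl]-2-(4-methoxyphenyl)ethanone F7.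
- H2O2 (THF, 0 → 25 °C) oxidises it to 1-[7-hydroxy-5-methoxy-2,2-dimethyl-3-(phenylseleninyl)-3,4-dihydro-2H-chromen-6-yl]-2-(4-methoxyphenyl)ethanone F8.
- Syn-elimination of F8 can only run towards C4 and gives 17.

**Further compounds**
F1 | step 6 | 1-(2,4-dihydroxy-6-methoxyphenyl)-2-(4-methoxyphenyl)ethanone | COc1ccc(CC(=O)c2c(O)cc(O)cc2OC)cc1
F2 | step 6 | 1-[2-hydroxy-6-methoxy-4-(methoxymethoxy)phenyl]-2-(4-methoxyphenyl)ethanone | COCOc1cc(O)c(C(=O)Cc2ccc(OC)cc2)c(OC)c1
F3 | step 6 | 1-[2-methoxy-4-(methoxymethoxy)-6-(3-methylbut-2-en-1-yloxy)phenyl]-2-(4-methoxyphenyl)ethanone | COCOc1cc(OCC=C(C)C)c(C(=O)Cc2ccc(OC)cc2)c(OC)c1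
F4 | step 6 | 1-[6-hydroxy-2-methoxy-4-(methoxymethoxy)-3-(3-methylbut-2-en-1-yl)phenyl]-2-(4-methoxyphenyl)ethanone | COCOc1cc(O)c(C(=O)Cc2ccc(OC)cc2)c(OC)c1CC=C(C)C
F5 | step 5 | (4-methoxyphenyl)acetaldehyde | COc1ccc(CC=O)cc1
F6 | step 5 | 4-methoxy-1-(4-methoxyphenyl)but-3-yn-2-ol (racemic) | COC#CC(O)Cc1ccc(OC)cc1
F7 | step 7 | 1-[7-hydroxy-5-methoxy-2,2-dimethyl-3-(phenylselanyl)-3,4-dihydro-2H-chromen-6-yl]-2-(4-methoxyphenyl)ethanone (racemic) | COc1ccc(CC(=O)c2c(O)cc3OC(C)(C)C([Se]c4ccccc4)Cc3c2OC)cc1
F8 | step 7 | 1-[7-hydroxy-5-methoxy-2,2-dimethyl-3-(phenylseleninyl)-3,4-dihydro-2H-chromen-6-yl]-2-(4-methoxyphenyl)ethanone (diastereomer mixture) | COc1ccc(CC(=O)c2c(O)cc3OC(C)(C)C([Se](=O)c4ccccc4)Cc3c2OC)cc1
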